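The numbers in the tables are calculated for an exercise; the scatter is artificial.

Start with the easy end: once the solid substrate has dissolved, with the gas held, treat [starting material] as a pseudo-first-order fall. Take blue's last two readings for the fall constant, the fraction of [starting material] lost per day, 0.601 /d.

| setting | teal | blue | flask |
|---|---|---|---|
| solid substrate | 0.025 M | 0.038 M | 0.050 M |
| gas | 7.4 mM (held) | 7.4 mM (held) | 7.4 mM (held) |
| remark | run made earlier | run made earlier |  |
| time |  |  | 5.0 d |

- teal (time / d: first product / %, starting material / %): 1.04: 17, 66; 2.08: 24, 32; 3.00: 22, 16; 4.00: 17, 15
- blue (time / d: first product / %, starting material / %): 0.500: 8, 56; 1.25: 19, 60; 2.50: 27, 32; 4.00: 15, 13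

(readings scatter by 2 percentage points)

1. the first product standing at 5.0 d, as a percentage of the solid substrate charged
2. concentration of starting material in solution at 5.0 d, in percent of saturation

- solid substrate is a solid; its amount is given per volume of the solution
- at the start none of the solid substrate is in solution
- at the start none of the gas is in solution
- starting material is what solid substrate becomes in solution
- starting material means what is dissolved; the solid is not counted in it

Now the other end. Use blue's reading at 1.25 d, 22.8 mM, as a floor for saturation, and take that floor as the level held while solid stands. Join the ends: material leaves at the fall constant times that level, so my reckoning has blue's solid lasting 1.11 d, before 2.50 d.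

Your flask holds 0.050 M of solid substrate. Expect its solid to last 1.99 d, against the forecast's 2.1 d. Expect [starting material] of 3.73 mM at 5.0 d, which is 16.4% of saturation if saturation stands at that floor. Leave the gas at 7.4 mM: the constant was read there.

The forecast says 12% and 17%, from “solid dissolving quickly up to a saturation limit”. I have no reckoning of my own for the first product, so I take its figure.

    reagent + first product → double product (k = 9.30 × 10⁻⁴ /M/s)
    solid substrate ⇌ starting material, rate k2*(cs2 - [starting material]) while solid is left; crystals form when [starting material] > cs2 (solubility = 37.0 mM, k = 2.30 × 10⁻⁵ /s)
    starting material + reagent → other mono adduct (k = 3.10 × 10⁻⁴ /M/s)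
    starting material + reagent → first product (k = 6.30 × 10⁻⁴ /M/s)
    gas ⇌ reagent, rate k5*(csat - [reagent]) (kL = 7.60 × 10⁻⁴ /s)
    reagent + other mono adduct → double product (k = 0.00280 /M/s)

The flask gives 13.8% and 11.2%. Saturation is 37 mM, above the blue level. Carry the fall constant from the flask's 35.8% at 2.50 d: it predicts 7.97% of the charge at 5.0 d, and the flask holds 8.32%. With 0.085 M charged, the same join predicts 20.3% of the charge as starting material at 5.0 d, and that flask holds 17.4%.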